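**Retrosynthetic overview**
1. Last bond: the C6–O lactone bond, made by an acid-catalysed transannular lactonization in which an endo acrylate displaces the ether bridge of an 8-oxabicyclo[3.2.1]octane with inversion (new reaction); this also frees the C9 hydroxyl.
2. Before that, on the rigid oxabicycle: exo addition of a crotonoyl anion equivalent to the C1 ketone, exo enolate hydroxylation at C5 with isovalerylation under kinetic resolution, and ester α-methylenation.
3. C7 is set by exo hydrogenation of the bicyclic alkene; the carbon skeleton comes from a (4+3) cycloaddition of a 3-furylacetate with the oxyallyl cation from 3-chlorobutan-2-one.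
4. Ring order: cycloheptanone and bridging tetrahydrofuran together in the cycloaddition; the γ-lactone last, at the expense of the tetrahydrofuran.

Atom labels C1 to C15 are those of the target (ring C1, C5 to C10; lactone C11 to C13; side chain C2 to C4 and C15).
Assumption: racemates 7 to 14 are drawn as the enantiomer that is carried on, and in step 6 the (S)-catalyst is taken to acylate that enantiomer (usual π-stacking model for this catalyst class); if the sense is reversed, the (R)-catalyst is used.

**Step 1**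
Reactants: 1 3-bromofuran; 2 tert-butyl acetate
Product: 4 tert-butyl 2-(furan-3-yl)acetate, via lithium enolate 3 (not isolated)
Conditions: LiN(SiMe3)2 (2.2 equiv), Pd(dba)2 (1 mol%), P(t-Bu)3 (1 mol%), toluene, rt
Reagents that add atoms: none
Why: Pd-catalysed α-arylation of an ester enolate (Buchwald–Hartwig type), in which zerovalent palladium inserts into the C–Br bond and the lithium enolate couples at C3 of the furan; no stereocentre is formed.

**Step 2**
Reactants: 4 tert-butyl 2-(furan-3-yl)acetate; 5 3-chlorobutan-2-one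
Product: 7 tert-butyl 2-[rac-(1R,2S,5R)-2-methyl-3-oxo-8-oxabicyclo[3.2.1]oct-6-en-6-yl]acetate, via oxyallyl cation 6 (not isolated)
Conditions: 5 (2 equiv), NaOCH2CF3 (2 equiv, slow addition), CF3CH2OH, 0 °C to rt
Reagents that add atoms: none
Why: Föhlisch-type (4+3) cycloaddition, in which the unhindered CH2 terminus of cation 6 bonds to the more nucleophilic furan C2 (next to the side chain) and the CHMe terminus closes onto C5, so the methyl group ends up remote from the side chain (expected, not proven, as the major regioisomer), and the basic medium equilibrates it to the equatorial position anti to the O bridge (C9 and C10 relative configuration); racemic.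

**Step 3**
Reactants: 7 bicyclic enone ester from step 2
Product: 8 tert-butyl 2-[rac-(1R,2S,5R,6S)-2-methyl-3-oxo-8-oxabicyclo[3.2.1]octan-6-yl]acetate
Conditions: H2 (1 atm), Pd/C (5%), EtOAc, rt
Reagents that add atoms: none
Why: Heterogeneous hydrogenation delivers H2 to the exposed exo face (syn to the O bridge) of the bicyclic alkene, which pushes the side chain into the endo position and sets C7 of the target.

**Step 4**
Reactants: 8 saturated keto ester
Product: 12 tert-butyl 2-[rac-(1R,2S,5R,6S)-2-methyl-3-oxo-8-oxabicyclo[3.2.1]octan-6-yl]prop-2-enoate, via dilithium bis-enolate 9 (not isolated), via Mannich base 10 (not isolated), via methiodide 11 (not isolated)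
Conditions: LiN(i-Pr)2 (2.2 equiv), THF, −78 to −40 °C; CH2=NMe2+ I− (1.0 equiv), −78 to 0 °C; aq NH4Cl; then MeI, MeOH, rt; then NaHCO3, CH2Cl2/H2O
Reagents that add atoms: N,N-dimethylmethyleneiminium iodide, C=[N+](C)C.[I-]
Why: Eschenmoser α-methylenation through a dianion, in which the ketone is protected as its kinetic enolate (CH2 side) while the more reactive ester enolate alone is aminomethylated, and quaternisation with E1cB elimination gives the acrylate; no stereocentre is touched.

**Step 5**
Reactants: 12 keto acrylate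
Product: 14 tert-butyl 2-[rac-(1R,2S,4S,5S,6S)-4-hydroxy-2-methyl-3-oxo-8-oxabicyclo[3.2.1]octan-6-yl]prop-2-enoate, via potassium enolate 13 (not isolated)
Conditions: KN(SiMe3)2 (1.1 equiv), THF, −78 °C; 3-phenyl-2-(phenylsulfonyl)oxaziridine (1.3 equiv), −78 °C; aq NH4Cl
Reagents that add atoms: 3-phenyl-2-(phenylsulfonyl)oxaziridine, O=S(=O)(N1OC1c1ccccc1)c1ccccc1
Why: Davis-type enolate hydroxylation, with kinetic deprotonation at the CH2 α-carbon and oxygen transfer to the exo face of enolate 13 (the endo face is shielded by the ethano bridge and its side chain), giving the axial alcohol syn to the O bridge (C5 of the target); cyclisation of the enolate onto the acrylate would be a disfavoured 5-endo-trig closure.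

**Step 6**
Reactants: 14 racemic α-hydroxy ketone
Product: 15 tert-butyl 2-[(1R,2S,4S,5S,6S)-2-methyl-4-(3-methylbutanoyloxy)-3-oxo-8-oxabicyclo[3.2.1]octan-6-yl]prop-2-enoate
Conditions: (S)-2-phenyl-2,3-dihydrobenzo[d]imidazo[2,1-b]thiazole (5 mol%), (i-BuCO)2O (0.5 equiv), i-Pr2NEt (0.6 equiv), CHCl3, 0 °C, stopped at about 45% conversion
Reagents that add atoms: 3-methylbutanoic anhydride, CC(C)CC(=O)OC(=O)CC(C)C
Why: Acylative kinetic resolution of an α-hydroxy ketone by chiral isothiourea acyl-transfer catalysis, in which the acyl-isothiouronium ion recognises the carbonyl next to the carbinol and esterifies the drawn enantiomer much faster, so the isovalerate is installed and the racemate resolved in one operation; the slow enantiomer of 14 stays as the alcohol and is removed by chromatography.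

**Step 7**
Reactants: 15 α-acyloxy ketone; 16 (E)-1-methoxybuta-1,3-diene
Product: 20 tert-butyl 2-[(1R,2S,3S,4S,5S,6S)-3-[(2E)-but-2-enoyl]-3-hydroxy-2-methyl-4-(3-methylbutanoyloxy)-8-oxabicyclo[3.2.1]octan-6-yl]prop-2-enoate, via organolithium 17 (not isolated), via organocerium 18 (not isolated), via dienol ether adduct 19 (not isolated)
Conditions: 16 (3 equiv), t-BuLi (3 equiv), THF, −78 to −20 °C; CeCl3 (3.2 equiv), −78 °C; 15, −78 °C; then 1 M HCl, THF, 0 °C
Reagents that add atoms: water, O
Why: Organocerium 1,2-addition of an α-alkoxydienyl acyl-anion equivalent followed by enol ether hydrolysis; the weakly basic cerium reagent adds to the ketone rather than the esters and from the exo face (the endo face is blocked by the ethano bridge and the endo acrylate), which places the new C–C bond syn to the O bridge and the tertiary OH axial (C1 of the target), and aqueous acid converts the dienol ether into the conjugated (E)-enone.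

**Step 8**
Reactants: 20 bridged ether with endo tert-butyl acrylate
Product: 22 target lactone CNP0186412.1, via acrylic acid 21 (not isolated)
Conditions: CF3SO3H (20 mol%), (CF3)2CHOH/CH2Cl2 1:4, 0 °C to rt
Reagents that add atoms: none
Why: Proposed new method: acid-catalysed invertive transannular lactonization of an unstrained bridging ether, in which CF3SO3H removes the tert-butyl group as isobutene and activates the ether oxygen (helped by hydrogen bonding from the fluorinated alcohol), and the endo acrylic acid carbonyl, held anti-periplanar to the C6–O bond (dihedral about 165°), displaces the bridge oxygen at C6 in an SN2 manner, which forms the cis-fused α-methylene lactone, sets C6 by inversion, leaves the bridge oxygen on C9 as the free hydroxyl with retention, relieves the clash between the axial tertiary carbinol and the endo side chain and regenerates the acid; the closest known reactions are the acid-mediated acetolysis of 7-oxanorbornane bridges and the dealkylative lactonization of tert-butyl esters onto epoxides, oxetanes and halonium ions.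

**Compound list**
1 | 3-bromofuran | Brc1ccoc1 | starting material
2 | tert-butyl acetate | CC(=O)OC(C)(C)C | starting material
3 | lithium 1-tert-butoxyethenolate (lithium enolate of 2) | [Li+].[O-]C(=C)OC(C)(C)C | intermediate
4 | tert-butyl 2-(furan-3-yl)acetate | CC(C)(C)OC(=O)Cc1ccoc1 | intermediate
5 | 3-chlorobutan-2-one (racemic) | CC(Cl)C(C)=O | starting material
6 | 1-methyl-2-oxidoallyl cation (oxyallyl zwitterion) | C[CH+]C([O-])=C | intermediate
7 | tert-butyl 2-[rac-(1R,2S,5R)-2-methyl-3-oxo-8-oxabicyclo[3.2.1]oct-6-en-6-yl]acetate; methyl equatorial, anti to the O bridge, on the carbon remote from the side chain | O1[C@H]2C(CC(=O)OC(C)(C)C)=C[C@@H]1[C@H](C)C(=O)C2 | intermediate (racemic)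
8 | tert-butyl 2-[rac-(1R,2S,5R,6S)-2-methyl-3-oxo-8-oxabicyclo[3.2.1]octan-6-yl]acetate; side chain endo | O1[C@H]2[C@H](CC(=O)OC(C)(C)C)C[C@@H]1[C@H](C)C(=O)C2 | intermediate (racemic)
9 | dilithium bis-enolate of 8 (ketone enolate towards the CH2 carbon, ester enolate) | O1[C@H]2[C@H](C=C([O-])OC(C)(C)C)C[C@@H]1[C@H](C)C([O-])=C2.[Li+].[Li+] | intermediate
10 | Mannich base: tert-butyl 3-(dimethylamino)-2-[rac-(1R,2S,5R,6S)-2-methyl-3-oxo-8-oxabicyclo[3.2.1]octan-6-yl]propanoate, both epimers at the side-chain carbon | O1[C@H]2[C@H](C(CN(C)C)C(=O)OC(C)(C)C)C[C@@H]1[C@H](C)C(=O)C2 | intermediate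
11 | methiodide of 10 (trimethylammonium iodide) | O1[C@H]2[C@H](C(C[N+](C)(C)C)C(=O)OC(C)(C)C)C[C@@H]1[C@H](C)C(=O)C2.[I-] | intermediate
12 | tert-butyl 2-[rac-(1R,2S,5R,6S)-2-methyl-3-oxo-8-oxabicyclo[3.2.1]octan-6-yl]prop-2-enoate | O1[C@H]2[C@H](C(=C)C(=O)OC(C)(C)C)C[C@@H]1[C@H](C)C(=O)C2 | intermediate (racemic)
13 | potassium enolate of 12 (towards the CH2 carbon) | O1[C@H]2[C@H](C(=C)C(=O)OC(C)(C)C)C[C@@H]1[C@H](C)C([O-])=C2.[K+] | intermediate
14 | tert-butyl 2-[rac-(1R,2S,4S,5S,6S)-4-hydroxy-2-methyl-3-oxo-8-oxabicyclo[3.2.1]octan-6-yl]prop-2-enoate; hydroxyl axial, syn to the O bridge | O1[C@H]2[C@H](C(=C)C(=O)OC(C)(C)C)C[C@@H]1[C@H](C)C(=O)[C@H]2O | intermediate (racemic)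
15 | tert-butyl 2-[(1R,2S,4S,5S,6S)-2-methyl-4-(3-methylbutanoyloxy)-3-oxo-8-oxabicyclo[3.2.1]octan-6-yl]prop-2-enoate | O1[C@H]2[C@H](C(=C)C(=O)OC(C)(C)C)C[C@@H]1[C@H](C)C(=O)[C@H]2OC(=O)CC(C)C | intermediate
16 | (E)-1-methoxybuta-1,3-diene | CO/C=C/C=C | starting material
17 | [(1E)-1-methoxybuta-1,3-dien-1-yl]lithium | [Li]/C(OC)=C\C=C | intermediate
18 | dichloro[(1Z)-1-methoxybuta-1,3-dien-1-yl]cerium | Cl[Ce](Cl)/C(OC)=C\C=C | intermediate
19 | tert-butyl 2-[(1R,2S,3S,4S,5S,6S)-3-hydroxy-3-[(1E)-1-methoxybuta-1,3-dien-1-yl]-2-methyl-4-(3-methylbutanoyloxy)-8-oxabicyclo[3.2.1]octan-6-yl]prop-2-enoate | O1[C@H]2[C@H](C(=C)C(=O)OC(C)(C)C)C[C@@H]1[C@H](C)[C@@](O)(/C(OC)=C\C=C)[C@H]2OC(=O)CC(C)C | intermediate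
20 | tert-butyl 2-[(1R,2S,3S,4S,5S,6S)-3-[(2E)-but-2-enoyl]-3-hydroxy-2-methyl-4-(3-methylbutanoyloxy)-8-oxabicyclo[3.2.1]octan-6-yl]prop-2-enoate; tertiary OH axial, anti to the O bridge | O1[C@H]2[C@H](C(=C)C(=O)OC(C)(C)C)C[C@@H]1[C@H](C)[C@@](O)(C(=O)/C=C/C)[C@H]2OC(=O)CC(C)C | intermediate
21 | 2-[(1R,2S,3S,4S,5S,6S)-3-[(2E)-but-2-enoyl]-3-hydroxy-2-methyl-4-(3-methylbutanoyloxy)-8-oxabicyclo[3.2.1]octan-6-yl]prop-2-enoic acid | O1[C@H]2[C@H](C(=C)C(=O)O)C[C@@H]1[C@H](C)[C@@](O)(C(=O)/C=C/C)[C@H]2OC(=O)CC(C)C | intermediate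
22 | CNP0186412.1: (1S,5S,6R,7S,9R,10S)-1,9-dihydroxy-5-(3-methylbutanoyloxy)-2-oxo-4,5-secoguaia-3(E),11(13)-dien-12,6-olide | C=C1C(=O)O[C@@H]2[C@H]1C[C@@H](O)[C@H](C)[C@@](O)(C(=O)/C=C/C)[C@H]2OC(=O)CC(C)C | target

**Count**
Total steps: 8. Longest linear sequence: 8 (fully linear, 1 to 22). The material is racemic up to 14; step 6 discards at least half of it.

**Three steps most likely to fail**

Step 8 (the new reaction). Risks are no reaction, or ionisation at C9 with elimination instead of displacement at C6. The fallback uses known reactions only, sets out from 20 and comes back at 22. Me2BBr (CH2Cl2, −78 to 0 °C) cleaves the bridging ether by bromide attack at the less hindered C9 with inversion and gives the bromo alcohol tert-butyl ester F6, which keeps the C6 oxygen as a free hydroxyl. CF3CO2H removes the tert-butyl group to give the bromo hydroxy acid F7. A Mitsunobu lactonization (PPh3, diisopropyl azodicarboxylate, THF) closes the lactone with inversion at C6 to give the bromolactone F8. Displacement of the C9 bromide with HCO2Cs in DMF (second inversion at C9, net retention) gives the formate F9, and NaHCO3 in MeOH cleaves the formate to 22.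

Step 2 (regiochemistry and yield of the cycloaddition with a substituted furan used as the limiting partner). The fallback sets out from 4 and comes back at 7. Compound 4 is combined with the triethylsilyl enol ether of 1,1-dimethoxybutan-2-one F1 (made from the keto acetal with Et3SiOSO2CF3 and Et3N) under Me3SiOSO2CF3 catalysis in CH2Cl2 at −78 °C. The oxocarbenium terminus of this alkoxy-oxyallyl cation can only bond first to the more nucleophilic furan C2, so the regiochemistry is fixed electronically rather than sterically, giving the 4-methoxy ketone F2. SmI2 (THF/MeOH, −78 °C) then removes the α-methoxy group and returns 7.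

Step 7 (addition to a ketone hindered on both faces, in the presence of two esters and an acrylate). The fallback sets out from 15 and comes back at 20. The smaller reagent CH2=C(OEt)Li/CeCl3 (from ethyl vinyl ether and t-BuLi, THF, −78 °C) is added instead. The enol ether adduct F3 is hydrolysed on acidic work-up to the α-hydroxy methyl ketone F4. A boron aldol addition (Bu2BOSO2CF3, i-Pr2NEt, then CH3CHO, CH2Cl2, −78 °C) gives the β-hydroxy ketone F5, and acid-catalysed dehydration (camphorsulfonic acid, CH2Cl2, rt) gives the (E)-enone 20.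

**Further compounds**
F1 | step 2 | triethyl[(1,1-dimethoxybut-2-en-2-yl)oxy]silane | CC=C(O[Si](CC)(CC)CC)C(OC)OC
F2 | step 2 | tert-butyl 2-(4-methoxy-2-methyl-3-oxo-8-oxabicyclo[3.2.1]oct-6-en-6-yl)acetate (racemic, methoxy epimers) | O1[C@H]2C(CC(=O)OC(C)(C)C)=C[C@@H]1[C@H](C)C(=O)C2OC
F3 | step 7 | tert-butyl 2-[3-(1-ethoxyethenyl)-3-hydroxy-2-methyl-4-(3-methylbutanoyloxy)-8-oxabicyclo[3.2.1]octan-6-yl]prop-2-enoate | O1[C@H]2[C@H](C(=C)C(=O)OC(C)(C)C)C[C@@H]1[C@H](C)[C@@](O)(C(=C)OCC)[C@H]2OC(=O)CC(C)C
F4 | step 7 | tert-butyl 2-[3-acetyl-3-hydroxy-2-methyl-4-(3-methylbutanoyloxy)-8-oxabicyclo[3.2.1]octan-6-yl]prop-2-enoate | O1[C@H]2[C@H](C(=C)C(=O)OC(C)(C)C)C[C@@H]1[C@H](C)[C@@](O)(C(C)=O)[C@H]2OC(=O)CC(C)C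
F5 | step 7 | tert-butyl 2-[3-hydroxy-3-(3-hydroxybutanoyl)-2-methyl-4-(3-methylbutanoyloxy)-8-oxabicyclo[3.2.1]octan-6-yl]prop-2-enoate (carbinol epimers) | O1[C@H]2[C@H](C(=C)C(=O)OC(C)(C)C)C[C@@H]1[C@H](C)[C@@](O)(C(=O)CC(C)O)[C@H]2OC(=O)CC(C)C
F6 | step 8 | tert-butyl 2-[9-bromo-1,6-dihydroxy-10-methyl-5-(3-methylbutanoyloxy)-1-(but-2-enoyl)cyclohept-7-yl]prop-2-enoate (target numbering; C6 hydroxyl trans to the C7 side chain, C9 bromide inverted) | O[C@H]1[C@H](C(=C)C(=O)OC(C)(C)C)C[C@H](Br)[C@H](C)[C@@](O)(C(=O)/C=C/C)[C@H]1OC(=O)CC(C)C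
F7 | step 8 | the corresponding bromo hydroxy prop-2-enoic acid | O[C@H]1[C@H](C(=C)C(=O)O)C[C@H](Br)[C@H](C)[C@@](O)(C(=O)/C=C/C)[C@H]1OC(=O)CC(C)C
F8 | step 8 | 9-bromo-9-deoxy analogue of the target (bromide on the face opposite to the target hydroxyl) | C=C1C(=O)O[C@@H]2[C@H]1C[C@H](Br)[C@H](C)[C@@](O)(C(=O)/C=C/C)[C@H]2OC(=O)CC(C)C
F9 | step 8 | 9-O-formyl derivative of the target | C=C1C(=O)O[C@@H]2[C@H]1C[C@@H](OC=O)[C@H](C)[C@@](O)(C(=O)/C=C/C)[C@H]2OC(=O)CC(C)C
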